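The numbers of this flask are those of an exercise.

Product is made from free substrate, and free substrate is what the dormant form and the product leave over, so we reckon in fractions of the charge.

    substrate ⇌ dormant form (K1 = 2.62, k1 = 0.0212 s⁻¹)
    substrate + acid → weak acid + acid + product (k2 = 2.45 L mol⁻¹ s⁻¹)
    weak acid ⇌ conjugate base + acid, settled at all times (K3 = 1.0 × 10⁻⁶ M)
    substrate → weak acid + product (k4 = 3.86 × 10⁻⁴ s⁻¹)
    substrate + product ⇌ idle adduct, settled at all times (K5 = 29.4 L mol⁻¹)

substrate 0.16 M; acid 4.80 mM; time 2.0 min

1. part of the substrate that has reacted at 2.0 min
2. pH of the solution at 2.0 min

- acid is the free proton; pH is minus the decimal logarithm of its molar concentration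
- a species is counted by the substrate in it: one idle adduct counts as two
- amounts and yields of product count idle adduct too
- in an amount of product, one idle adduct counts as one product
- what has gone from substrate into another species counts as reacted, even if it can come back
- run time (flask): 2.0 min

The adduct is kept at balance, and the dormant form, by its own step with both directions counted, relaxes with a half-life of 0.394 min, shorter than the run. So we treat both as balanced and set up a small table: the weight of each form of unconverted substrate per part of free substrate. Free substrate weighs 1 and dormant form 2.62. The substrate in idle adduct weighs the adduct constant times the charge times the free product, which we guess at 33.3%, so 1.57. The dormant row is heavier than the adduct row.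

The table gives the free share, the part of the unconverted substrate that stands free: 19.3%. Acid comes back unchanged, so conversion is pseudo-first-order with 0.706 min⁻¹, much faster than the direct path's 0.02316 min⁻¹. We let free substrate start as the whole charge and sink to the free share with a time constant of 0.568 min, which gives an effective exposure of 0.845 min. That makes 44.9% product and leaves 10.6% free substrate, so we commit to 89.4% reacted. Free product then comes out at 28.3%, under our guess. Conjugate base comes to about 1.50 × 10⁻⁵ M, far below the acid, so the pH stays that of the charge.

The forecast gives 88.7% and pH 2.32, holding that “The acid is a catalyst and is not used up”. Our part reacted differs slightly from it.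

The simulation gives 89.5% and pH 2.32.

For the neighbour charged with 0.0012 M of acid, we keep the same time and guess free product at 10.0%. That neighbour's free share is 24.4% and its constant 0.176 min⁻¹. Its exposure is 0.919 min, giving 15.0% product and 20.8% free substrate, so 79.2% reacted. The simulated neighbour holds 15.8% product and 20.5% substrate, with 79.5% reacted.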